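**Strategy**

Atom labels follow the daucane skeleton: five-membered ring C1 (methyl-bearing quaternary fusion carbon), C2, C3, C4 (isopropyl carbinol), C5; seven-membered ring C1, C10, C9, C8 (formyl-bearing, C14 = CHO), C7, C6 (ester carbon), C5. The route rests on opening the seven-membered ring between C9 and C10. Because the C8=C9 enal is the conjugated isomer of a β,γ-unsaturated aldehyde, this bond can be made as an olefin: ring-closing metathesis joins a 2-methylpropenyl group on C1 to a vinyl group on C8 of a trans-disubstituted cyclopentane, closing the cycloheptene in one operation. Acetal hydrolysis then moves the olefin into conjugation. The feature exploited is the isolated C10 methylene flanked by quaternary C1 and the enal β-carbon C9.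

Key step: step 6

Remark: racemic aldehyde 8 is used, so 11, 13, 15 and 16 are carried as mixtures of epimers at C8 (left unspecified in the SMILES); this centre becomes sp2 in step 7.

**Route**

Step 1
Reactants: 1 3-ethoxycyclopent-2-en-1-one; 2 (2-methylprop-1-en-1-yl)magnesium bromide
Product: 4 3-(2-methylprop-1-en-1-yl)cyclopent-2-en-1-one, via carbinol adduct 3 (not isolated)
Conditions: THF, 0 °C to rt; then 1 M aq. HCl, 0 °C
Reagents that add atoms: water, O
Why: Stork–Danheiser reaction, in which 1,2-addition of the alkenyl Grignard reagent to the vinylogous ester followed by acid-mediated hydrolysis and dehydration should give the 3-alkenyl enone, with no stereocentre formed.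

Step 2
Reactants: 5 (E)-4,4-dimethoxybut-2-enal; 6 vinylmagnesium bromide
Product: 8 3-(dimethoxymethyl)pent-4-enal (racemic), via silyl enol ether 7 (not isolated)
Conditions: CuBr·SMe2 (5 mol %), TMSCl, THF, −78 °C; then aq. NH4Cl/AcOH buffer (pH 5), 0 °C
Reagents that add atoms: none
Why: Copper-catalysed, TMSCl-accelerated conjugate addition of the vinyl Grignard reagent to the enal should give the silyl enol ether, which is hydrolysed on work-up, and the new stereocentre at C8 is formed racemic, which is harmless because C8 becomes sp2 in step 7.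

Step 3
Reactants: 4 3-(2-methylprop-1-en-1-yl)cyclopent-2-en-1-one; 9 trimethylaluminium; 8 3-(dimethoxymethyl)pent-4-enal
Product: 11 (2S,3R)-2-[(1S)-3-(dimethoxymethyl)-1-hydroxypent-4-en-1-yl]-3-methyl-3-(2-methylprop-1-en-1-yl)cyclopentan-1-one (C8 epimers), via aluminium enolate 10 (not isolated)
Conditions: 9 (1.1 equiv), copper thiophene-2-carboxylate Cu(O2CC4H3S) (5 mol %), chiral BINOL-derived phosphoramidite (10 mol %, enantiomer selected for (R)-C1), Et2O, −30 °C; then 8 (1.5 equiv), −78 °C; aq. KNaC4H4O6
Reagents that add atoms: none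
Why: Copper-catalysed asymmetric 1,4-addition of the methyl group (the 1,6-position is blocked by the two methyl groups on the distal olefin carbon) should set the quaternary centre C1 under ligand control, and the resulting aluminium enolate should add to aldehyde 8 through a closed Zimmerman–Traxler transition state on the enolate face opposite the bulky 2-methylpropenyl group, which sets C5 (side chain cis to the methyl group) and the anti-related carbinol C6 in a tandem conjugate addition–aldol reaction.

Step 4
Reactants: 11 aldol from step 3; 12 isopropylmagnesium chloride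
Product: 13 (1R,2S,3R)-2-[(1S)-3-(dimethoxymethyl)-1-hydroxypent-4-en-1-yl]-3-methyl-3-(2-methylprop-1-en-1-yl)-1-(propan-2-yl)cyclopentan-1-ol
Conditions: 12 (3 equiv), anhydrous CeCl3 (3 equiv), THF, −78 to −20 °C; aq. NH4Cl
Reagents that add atoms: none
Why: CeCl3-promoted Grignard addition to the ketone should outpace enolisation, and the isopropyl group should enter on the carbonyl face opposite the C5 side chain (1,2-induction, reinforced by the alkoxide chelate lying on that lower face), which places the new hydroxyl group cis to C6 and sets C4.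

Step 5
Reactants: 13 diol from step 4; 14 4-(acetyloxy)benzoyl chloride
Product: 15 (1S)-3-(dimethoxymethyl)-1-[(1S,2R,5R)-2-hydroxy-5-methyl-5-(2-methylprop-1-en-1-yl)-2-(propan-2-yl)cyclopentyl]pent-4-en-1-yl 4-(acetyloxy)benzoate
Conditions: pyridine, DMAP (10 mol %), CH2Cl2, 0 °C to rt
Reagents that add atoms: none
Why: DMAP-catalysed acylation with the acid chloride should take the secondary C6 hydroxyl group selectively because the tertiary C4 hydroxyl group is far less reactive, and no stereocentre is touched.

Step 6
Reactants: 15 diene ester from step 5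
Product: 16 (3R,3aS,4S,8aR)-6-(dimethoxymethyl)-3-hydroxy-8a-methyl-3-(propan-2-yl)-1,2,3,3a,4,5,6,8a-octahydroazulen-4-yl 4-(acetyloxy)benzoate
Conditions: second-generation Hoveyda–Grubbs catalyst RuCl2(H2IMes)(=CH-C6H4-2-OiPr) (10 mol %), toluene (2 mM), 80 °C, argon sparge
Reagents that add atoms: none
Why: The ruthenium alkylidene should load onto the unhindered vinyl group at C9, add across the C10=CMe2 olefin through a metallacyclobutane ([2+2]) and cyclorevert to release 2-methylpropene, so that C9 and C10 are joined as a ring olefin. The closest known reaction type is ring-closing olefin metathesis of a 1,8-diene to a cycloheptene in which a prenyl-type trisubstituted olefin serves as the second partner. The seven-membered ring (C1, C10, C9, C8, C7, C6, C5) closes in an endocyclic sense, both metathesised carbons becoming ring atoms, onto the preformed trans-1,2-disubstituted cyclopentane, which gives the trans-fused bicycle. No stereocentre is created: the C9=C10 geometry is necessarily Z in a seven-membered ring and C1, C4, C5 and C6 are untouched, while both C8 epimers cyclise and converge in step 7. The step needs ring closure to outrun intermolecular cross-metathesis and olefin migration; high dilution, removal of the volatile alkene and the fact that the trisubstituted olefin on the quaternary carbon C1 cannot homodimerise should secure this.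

Step 7
Reactants: 16 bicyclic acetal from step 6
Product: 19 (3R,3aS,4S,8aR)-6-formyl-3-hydroxy-8a-methyl-3-(propan-2-yl)-1,2,3,3a,4,5,8,8a-octahydroazulen-4-yl 4-hydroxybenzoate (target), via unconjugated aldehyde 17 (not isolated), via acetoxy enal 18 (not isolated)
Conditions: HCl (10 mol %), THF–H2O 4:1, rt; then MeOH, K2CO3 (2 equiv), 0 °C; aq. NH4Cl
Reagents that add atoms: water, O
Why: Acid-catalysed acetal hydrolysis should unmask the C14 aldehyde, and carbonate base should then move the C9=C10 olefin into conjugation through the dienolate (giving the thermodynamically favoured trisubstituted C8=C9 enal and erasing the C8 stereocentre) and cleave the aryl acetate by transesterification much faster than the hindered secondary benzoate, which is further protected once the phenoxide has formed.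

**Compound list**

1 | 3-ethoxycyclopent-2-en-1-one | CCOC1=CC(=O)CC1 | starting material
2 | (2-methylprop-1-en-1-yl)magnesium bromide | CC(C)=C[Mg]Br | starting material
3 | 3-ethoxy-1-(2-methylprop-1-en-1-yl)cyclopent-2-en-1-ol (racemic, present as its magnesium alkoxide) | CCOC1=CC(O)(C=C(C)C)CC1 | intermediate
4 | 3-(2-methylprop-1-en-1-yl)cyclopent-2-en-1-one | CC(C)=CC1=CC(=O)CC1 | intermediate
5 | (E)-4,4-dimethoxybut-2-enal | COC(OC)/C=C/C=O | starting material
6 | vinylmagnesium bromide | C=C[Mg]Br | starting material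
7 | {[3-(dimethoxymethyl)penta-1,4-dien-1-yl]oxy}trimethylsilane (racemic) | COC(OC)C(C=C)C=CO[Si](C)(C)C | intermediate
8 | 3-(dimethoxymethyl)pent-4-enal (racemic) | COC(OC)C(C=C)CC=O | intermediate
9 | trimethylaluminium | C[Al](C)C | starting material
10 | dimethyl{[(3R)-3-methyl-3-(2-methylprop-1-en-1-yl)cyclopent-1-en-1-yl]oxy}alumane | C[Al](C)OC1=C[C@@](C)(C=C(C)C)CC1 | intermediate
11 | (2S,3R)-2-[(1S)-3-(dimethoxymethyl)-1-hydroxypent-4-en-1-yl]-3-methyl-3-(2-methylprop-1-en-1-yl)cyclopentan-1-one (C8 epimers) | O=C1CC[C@](C)(C=C(C)C)[C@H]1[C@@H](O)CC(C=C)C(OC)OC | intermediate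
12 | isopropylmagnesium chloride | CC(C)[Mg]Cl | starting material
13 | (1R,2S,3R)-2-[(1S)-3-(dimethoxymethyl)-1-hydroxypent-4-en-1-yl]-3-methyl-3-(2-methylprop-1-en-1-yl)-1-(propan-2-yl)cyclopentan-1-ol (C8 epimers) | CC(C)[C@]1(O)CC[C@](C)(C=C(C)C)[C@H]1[C@@H](O)CC(C=C)C(OC)OC | intermediate
14 | 4-(acetyloxy)benzoyl chloride | CC(=O)Oc1ccc(cc1)C(Cl)=O | starting material
15 | (1S)-3-(dimethoxymethyl)-1-[(1S,2R,5R)-2-hydroxy-5-methyl-5-(2-methylprop-1-en-1-yl)-2-(propan-2-yl)cyclopentyl]pent-4-en-1-yl 4-(acetyloxy)benzoate (C8 epimers) | CC(C)[C@]1(O)CC[C@](C)(C=C(C)C)[C@H]1[C@@H](OC(=O)c2ccc(OC(C)=O)cc2)CC(C=C)C(OC)OC | intermediate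
16 | (3R,3aS,4S,8aR)-6-(dimethoxymethyl)-3-hydroxy-8a-methyl-3-(propan-2-yl)-1,2,3,3a,4,5,6,8a-octahydroazulen-4-yl 4-(acetyloxy)benzoate (C8 epimers; azulene C6 = C8) | CC(C)[C@]1(O)CC[C@]2(C)C=CC(C(OC)OC)C[C@H](OC(=O)c3ccc(OC(C)=O)cc3)[C@H]21 | intermediate
17 | (3R,3aS,4S,8aR)-6-formyl-3-hydroxy-8a-methyl-3-(propan-2-yl)-1,2,3,3a,4,5,6,8a-octahydroazulen-4-yl 4-(acetyloxy)benzoate (C8 epimers) | CC(C)[C@]1(O)CC[C@]2(C)C=CC(C=O)C[C@H](OC(=O)c3ccc(OC(C)=O)cc3)[C@H]21 | intermediate
18 | (3R,3aS,4S,8aR)-6-formyl-3-hydroxy-8a-methyl-3-(propan-2-yl)-1,2,3,3a,4,5,8,8a-octahydroazulen-4-yl 4-(acetyloxy)benzoate | CC(C)[C@]1(O)CC[C@]2(C)CC=C(C=O)C[C@H](OC(=O)c3ccc(OC(C)=O)cc3)[C@H]21 | intermediate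
19 | (3R,3aS,4S,8aR)-6-formyl-3-hydroxy-8a-methyl-3-(propan-2-yl)-1,2,3,3a,4,5,8,8a-octahydroazulen-4-yl 4-hydroxybenzoate | CC(C)[C@]1(O)CC[C@]2(C)CC=C(C=O)C[C@H](OC(=O)c3ccc(O)cc3)[C@H]21 | target

**Step count and risks**

Total step count: 7. Longest linear sequence: 6 (steps 1, 3, 4, 5, 6, 7).

Steps most likely to fail:

Step 3. The aluminium enolate may discriminate poorly between its methyl-bearing and alkenyl-bearing faces, or the aldol may show low anti-selectivity, so that C5/C6 diastereomers form. The fallback sets out from the unseparated aldol mixture 11. Oxidation (Dess–Martin periodinane, NaHCO3, CH2Cl2) should give the 2-acylcyclopentanone (3R)-2-[3-(dimethoxymethyl)pent-4-enoyl]-3-methyl-3-(2-methylprop-1-en-1-yl)cyclopentan-1-one F1, in which C5 is configurationally labile. Asymmetric transfer hydrogenation under dynamic kinetic resolution (RuCl(p-cymene)[TsDPEN] as a single enantiomer selected for (S)-C6, HCO2H–Et3N) should then reduce the less hindered side-chain ketone and set C5 and C6 under catalyst control. The fallback comes back to the route at 11.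

Step 6. Initiation and ring closure at the two hindered olefins may be slow, so that oligomerisation through the vinyl group or olefin migration wins over cyclisation. The fallback sets out from 15. Ozonolysis of both olefins (O3, CH2Cl2–MeOH, −78 °C; Me2S) should give the dialdehyde (1S)-3-(dimethoxymethyl)-1-[(1S,2R,5S)-5-formyl-2-hydroxy-5-methyl-2-(propan-2-yl)cyclopentyl]-4-oxobutyl 4-(acetyloxy)benzoate F2. Intramolecular McMurry coupling (TiCl3(DME)1.5, Zn–Cu couple, DME, reflux, slow addition) should then form the same C9=C10 ring olefin by carbonyl coupling. The fallback comes back to the route at 16.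

Step 4. Enolisation, β-hydride reduction or retro-aldol cleavage of the metal aldolate may compete with addition to the hindered ketone. The fallback sets out from 11. Silylation (TESCl, imidazole, DMF) should give (2S,3R)-2-[(1S)-3-(dimethoxymethyl)-1-[(triethylsilyl)oxy]pent-4-en-1-yl]-3-methyl-3-(2-methylprop-1-en-1-yl)cyclopentan-1-one F3, which can no longer fragment. Addition of the organocerium reagent made from iPrLi and CeCl3 (THF, −78 °C) should give (1R,2S,3R)-2-[(1S)-3-(dimethoxymethyl)-1-[(triethylsilyl)oxy]pent-4-en-1-yl]-3-methyl-3-(2-methylprop-1-en-1-yl)-1-(propan-2-yl)cyclopentan-1-ol F4. Fluoride cleavage (TBAF, AcOH, THF) then comes back to the route at 13.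

**Further compounds**

F1 | step 3 | (3R)-2-[3-(dimethoxymethyl)pent-4-enoyl]-3-methyl-3-(2-methylprop-1-en-1-yl)cyclopentan-1-one | O=C1CC[C@](C)(C=C(C)C)C1C(=O)CC(C=C)C(OC)OC
F2 | step 6 | (1S)-3-(dimethoxymethyl)-1-[(1S,2R,5S)-5-formyl-2-hydroxy-5-methyl-2-(propan-2-yl)cyclopentyl]-4-oxobutyl 4-(acetyloxy)benzoate | CC(C)[C@]1(O)CC[C@](C)(C=O)[C@H]1[C@@H](OC(=O)c2ccc(OC(C)=O)cc2)CC(C=O)C(OC)OC
F3 | step 4 | (2S,3R)-2-[(1S)-3-(dimethoxymethyl)-1-[(triethylsilyl)oxy]pent-4-en-1-yl]-3-methyl-3-(2-methylprop-1-en-1-yl)cyclopentan-1-one | O=C1CC[C@](C)(C=C(C)C)[C@H]1[C@@H](O[Si](CC)(CC)CC)CC(C=C)C(OC)OC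
F4 | step 4 | (1R,2S,3R)-2-[(1S)-3-(dimethoxymethyl)-1-[(triethylsilyl)oxy]pent-4-en-1-yl]-3-methyl-3-(2-methylprop-1-en-1-yl)-1-(propan-2-yl)cyclopentan-1-ol | CC(C)[C@]1(O)CC[C@](C)(C=C(C)C)[C@H]1[C@@H](O[Si](CC)(CC)CC)CC(C=C)C(OC)OC
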